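**Assumption:** all compounds marked "starting material" in the compound list are purchasable, and ring carbons are referred to by germacrane numbering (C1–C15; lactone carbons C7, C8, C11–C13).

## Retrosynthetic overview

1. Target ⇒ ring-closing metathesis at C1=C10 of a seco-diene; the ten-membered carbocycle is the second and last ring formed.
2. Seco-diene = trans-α-methylene-γ-butyrolactone (first ring) ⇒ C7–C8 bond by chiral Brønsted acid-catalysed allylboration/lactonisation of an achiral aldehyde with an achiral (2Z)-2-(methoxycarbonyl)allylboronate; both stereocentres are set here.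
3. Allylboronate ⇒ ynoate syn-hydroalumination/borylmethylation; ynoate ⇒ allylic bromide + methyl propiolate; (Z)-C4=C5 ⇒ iron-catalysed syn-carbomagnesiation of mono-silylated but-2-yne-1,4-diol; C15 ester by Steglich coupling.
4. Aldehyde (C8–C10, C14) ⇒ monomethyl itaconate by acid reduction, silylation and ester half-reduction.

## Route

Step 1
Reactants: 1 4-[(tert-butyldimethylsilyl)oxy]but-2-yn-1-ol; 2 but-3-enylmagnesium bromide
Product: 3 (2Z)-3-{[(tert-butyldimethylsilyl)oxy]methyl}hepta-2,6-dien-1-ol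
Conditions: 2 (3.5 equiv), Fe(acac)3 (15 mol%), THF, −78 → 0 °C; then H2O
Reagents that add atoms: none
Why: Iron-catalysed, alkoxide-directed syn-carbomagnesiation of a propargylic alcohol puts the butenyl group on the alkyne carbon remote from the hydroxyl and H (after quench) on the near one from the same face, so CH2OTBS ends cis to CH2OH and the C4=C5 geometry of the target is fixed (no stereocentre).

Step 2
Reactants: 3 (2Z)-3-{[(tert-butyldimethylsilyl)oxy]methyl}hepta-2,6-dien-1-ol
Product: 4 (2Z)-1-bromo-3-{[(tert-butyldimethylsilyl)oxy]methyl}hepta-2,6-diene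
Conditions: CBr4, PPh3, CH2Cl2, −20 °C
Reagents that add atoms: carbon tetrabromide (BrC(Br)(Br)Br)
Why: Appel bromination of a primary allylic alcohol proceeds by SN2 under neutral, cold conditions without allylic shift or loss of olefin geometry, and the silyl ether survives.

Step 3
Reactants: 4 (2Z)-1-bromo-3-{[(tert-butyldimethylsilyl)oxy]methyl}hepta-2,6-diene; 5 methyl propiolate
Product: 6 methyl (5Z)-6-{[(tert-butyldimethylsilyl)oxy]methyl}deca-5,9-dien-2-ynoate
Conditions: 5 (1.5 equiv), CuI (20 mol%), Cs2CO3 (1.2 equiv), DMF, 20 °C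
Reagents that add atoms: none
Why: Copper acetylide alkylation (copper-catalysed sp–sp3 coupling of a terminal alkyne with an allylic bromide) occurs at the primary carbon and forms the C6–C7 bond, and the carbonate base is mild enough to leave the skipped enynoate unisomerised.

Step 4
Reactants: 6 methyl (5Z)-6-{[(tert-butyldimethylsilyl)oxy]methyl}deca-5,9-dien-2-ynoate; 7 2-(chloromethyl)-4,4,5,5-tetramethyl-1,3,2-dioxaborolane
Product: 9 methyl (2Z,5Z)-6-{[(tert-butyldimethylsilyl)oxy]methyl}-2-[(4,4,5,5-tetramethyl-1,3,2-dioxaborolan-2-yl)methyl]deca-2,5,9-trienoate, via alkenylalane 8 (not isolated)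
Conditions: i-Bu2AlH (1.2 equiv), HMPA (2 equiv), THF, 0 °C; then 7 (1.5 equiv), 0 → 20 °C
Reagents that add atoms: none
Why: Syn-hydroalumination of the ynoate by the i-Bu2AlH–HMPA complex (conjugate hydride delivery without carbonyl reduction) gives the α-alumino enoate, which is homologated by the chloromethylboronate through an ate complex and 1,2-migration (Matteson-type) with retention, leaving the C6 chain cis to CO2Me.

Step 5
Reactants: 9 methyl (2Z,5Z)-6-{[(tert-butyldimethylsilyl)oxy]methyl}-2-[(4,4,5,5-tetramethyl-1,3,2-dioxaborolan-2-yl)methyl]deca-2,5,9-trienoate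
Product: 10 methyl (2Z,5Z)-6-(hydroxymethyl)-2-[(4,4,5,5-tetramethyl-1,3,2-dioxaborolan-2-yl)methyl]deca-2,5,9-trienoate
Conditions: CSA (10 mol%), MeOH/CH2Cl2 (1:1), 0 °C
Reagents that add atoms: none
Why: Acid-catalysed methanolysis removes the primary allylic silyl ether, while the ester-deactivated pinacol allylboronate and the enoate are inert to these conditions.

Step 6
Reactants: 10 methyl (2Z,5Z)-6-(hydroxymethyl)-2-[(4,4,5,5-tetramethyl-1,3,2-dioxaborolan-2-yl)methyl]deca-2,5,9-trienoate; 11 2-hydroxy-2-methylpropanoic acid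
Product: 12 methyl (2Z,5Z)-6-{[(2-hydroxy-2-methylpropanoyl)oxy]methyl}-2-[(4,4,5,5-tetramethyl-1,3,2-dioxaborolan-2-yl)methyl]deca-2,5,9-trienoate
Conditions: 11 (1.5 equiv), EDC·HCl, DMAP (10 mol%), CH2Cl2, 0 → 20 °C
Reagents that add atoms: none
Why: Steglich esterification acylates the unhindered primary allylic alcohol, whereas the tertiary hydroxyl of the acid is too hindered to compete, so the C15 ester is installed without a protecting group.

Step 7
Reactants: 13 4-methoxy-2-methylidene-4-oxobutanoic acid (monomethyl itaconate)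
Product: 14 methyl 3-(hydroxymethyl)but-3-enoate
Conditions: BH3·SMe2 (1.05 equiv), THF, −10 → 20 °C; then H2O
Reagents that add atoms: none
Why: Borane reduces the carboxylic acid chemoselectively (via the acyloxyborane) in the presence of the methyl ester, and one equivalent leaves no B–H to hydroborate the alkene.

Step 8
Reactants: 14 methyl 3-(hydroxymethyl)but-3-enoate
Product: 15 methyl 3-{[(tert-butyldimethylsilyl)oxy]methyl}but-3-enoate
Conditions: TBSCl, imidazole, CH2Cl2, 0 °C
Reagents that add atoms: tert-butyldimethylsilyl chloride (CC(C)(C)[Si](C)(C)Cl)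
Why: Standard silylation of the primary alcohol (used crude from step 7) blocks lactonisation and masks the future C14 hydroxyl.

Step 9
Reactants: 15 methyl 3-{[(tert-butyldimethylsilyl)oxy]methyl}but-3-enoate
Product: 16 3-{[(tert-butyldimethylsilyl)oxy]methyl}but-3-enal
Conditions: i-Bu2AlH (1.05 equiv), CH2Cl2, −78 °C; then H2O, −78 → 0 °C
Reagents that add atoms: none
Why: Half-reduction of the ester through the cold-stable aluminium hemiacetal gives the β,γ-unsaturated aldehyde, which is used at once to avoid migration of the double bond into conjugation.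

Step 10
Reactants: 12 methyl (2Z,5Z)-6-{[(2-hydroxy-2-methylpropanoyl)oxy]methyl}-2-[(4,4,5,5-tetramethyl-1,3,2-dioxaborolan-2-yl)methyl]deca-2,5,9-trienoate; 16 3-{[(tert-butyldimethylsilyl)oxy]methyl}but-3-enal
Product: 19 (4R,5S)-5-[2-(hydroxymethyl)prop-2-en-1-yl]-4-[(2Z)-3-{[(2-hydroxy-2-methylpropanoyl)oxy]methyl}hepta-2,6-dien-1-yl]-3-methylideneoxolan-2-one, via borate adduct 17 (not isolated), via silyl lactone 18 (not isolated)
Conditions: 16 (1.5 equiv), (R)-3,3'-bis(2,4,6-triisopropylphenyl)-BINOL N-triflylphosphoramide (10 mol%), 4 Å MS, toluene, −20 → 20 °C; then p-TsOH·H2O (0.3 equiv), MeOH, 20 °C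
Reagents that add atoms: none
Why: Proposed new method: chiral Brønsted acid-catalysed allylboration of an aldehyde with a γ-substituted 2-(methoxycarbonyl)allyl pinacolboronate (closest known reactions: chiral phosphoric acid-catalysed allylboration with simple allyl and crotyl pinacolboronates, and achiral triflic acid- or Sc(OTf)3-catalysed additions of 2-alkoxycarbonyl allylboronates), in which the stronger N-triflylphosphoramide hydrogen-bonds the pseudo-axial boronate oxygen to activate the ester-deactivated boron while its phosphoryl oxygen holds the formyl C–H, so that the closed chair transition state exposes the Re face of 16 (8S) and the (2Z) geometry places the C6 chain equatorial (anti addition, 7R), after which acidic methanol cleaves the borate, closes the trans lactone and removes the silyl group.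

Step 11
Reactants: 19 (4R,5S)-5-[2-(hydroxymethyl)prop-2-en-1-yl]-4-[(2Z)-3-{[(2-hydroxy-2-methylpropanoyl)oxy]methyl}hepta-2,6-dien-1-yl]-3-methylideneoxolan-2-one
Product: 20 (1(10)E,4Z,7R,8S)-14-hydroxy-15-[(2-hydroxy-2-methylpropanoyl)oxy]germacra-1(10),4,11(13)-trien-12,8-olide (target)
Conditions: second-generation Hoveyda–Grubbs catalyst RuCl2(=CH-C6H4-2-OiPr)(H2IMes) (15 mol%), 1,4-benzoquinone (30 mol%), toluene (0.5 mM), 80 °C
Reagents that add atoms: none
Why: Ring-closing metathesis loads ruthenium on the monosubstituted C1 vinyl group and closes onto the 1,1-disubstituted olefin (activated by its free allylic hydroxyl), and the ten-membered ring can only accommodate the new trisubstituted C1=C10 bond with C2 and C9 cis, which is the required (E) isomer; no stereocentre is touched.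

## Compound list

1 | 4-[(tert-butyldimethylsilyl)oxy]but-2-yn-1-ol | OCC#CCO[Si](C)(C)C(C)(C)C | starting material
2 | but-3-enylmagnesium bromide | C=CCC[Mg]Br | starting material
3 | (2Z)-3-{[(tert-butyldimethylsilyl)oxy]methyl}hepta-2,6-dien-1-ol | OC/C=C(\CO[Si](C)(C)C(C)(C)C)CCC=C | intermediate
4 | (2Z)-1-bromo-3-{[(tert-butyldimethylsilyl)oxy]methyl}hepta-2,6-diene | BrC/C=C(\CO[Si](C)(C)C(C)(C)C)CCC=C | intermediate
5 | methyl propiolate | C#CC(=O)OC | starting material
6 | methyl (5Z)-6-{[(tert-butyldimethylsilyl)oxy]methyl}deca-5,9-dien-2-ynoate | COC(=O)C#CC/C=C(\CO[Si](C)(C)C(C)(C)C)CCC=C | intermediate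
7 | 2-(chloromethyl)-4,4,5,5-tetramethyl-1,3,2-dioxaborolane | ClCB1OC(C)(C)C(C)(C)O1 | starting material
8 | methyl (2E,5Z)-2-(diisobutylalumanyl)-6-{[(tert-butyldimethylsilyl)oxy]methyl}deca-2,5,9-trienoate (C4 chain cis to CO2Me) | COC(=O)/C([Al](CC(C)C)CC(C)C)=C\C/C=C(\CO[Si](C)(C)C(C)(C)C)CCC=C | intermediate
9 | methyl (2Z,5Z)-6-{[(tert-butyldimethylsilyl)oxy]methyl}-2-[(4,4,5,5-tetramethyl-1,3,2-dioxaborolan-2-yl)methyl]deca-2,5,9-trienoate | COC(=O)/C(CB1OC(C)(C)C(C)(C)O1)=C\C/C=C(\CO[Si](C)(C)C(C)(C)C)CCC=C | intermediate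
10 | methyl (2Z,5Z)-6-(hydroxymethyl)-2-[(4,4,5,5-tetramethyl-1,3,2-dioxaborolan-2-yl)methyl]deca-2,5,9-trienoate | COC(=O)/C(CB1OC(C)(C)C(C)(C)O1)=C\C/C=C(\CO)CCC=C | intermediate
11 | 2-hydroxy-2-methylpropanoic acid | CC(C)(O)C(=O)O | starting material
12 | methyl (2Z,5Z)-6-{[(2-hydroxy-2-methylpropanoyl)oxy]methyl}-2-[(4,4,5,5-tetramethyl-1,3,2-dioxaborolan-2-yl)methyl]deca-2,5,9-trienoate | COC(=O)/C(CB1OC(C)(C)C(C)(C)O1)=C\C/C=C(\COC(=O)C(C)(C)O)CCC=C | intermediate
13 | 4-methoxy-2-methylidene-4-oxobutanoic acid (monomethyl itaconate) | COC(=O)CC(=C)C(=O)O | starting material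
14 | methyl 3-(hydroxymethyl)but-3-enoate | COC(=O)CC(=C)CO | intermediate
15 | methyl 3-{[(tert-butyldimethylsilyl)oxy]methyl}but-3-enoate | COC(=O)CC(=C)CO[Si](C)(C)C(C)(C)C | intermediate
16 | 3-{[(tert-butyldimethylsilyl)oxy]methyl}but-3-enal | O=CCC(=C)CO[Si](C)(C)C(C)(C)C | intermediate
17 | methyl (3R,4S)-6-{[(tert-butyldimethylsilyl)oxy]methyl}-3-[(2Z)-3-{[(2-hydroxy-2-methylpropanoyl)oxy]methyl}hepta-2,6-dien-1-yl]-2-methylidene-4-[(4,4,5,5-tetramethyl-1,3,2-dioxaborolan-2-yl)oxy]hept-6-enoate | COC(=O)C(=C)[C@@H](C/C=C(\COC(=O)C(C)(C)O)CCC=C)[C@H](CC(=C)CO[Si](C)(C)C(C)(C)C)OB1OC(C)(C)C(C)(C)O1 | intermediate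
18 | (4R,5S)-5-(2-{[(tert-butyldimethylsilyl)oxy]methyl}prop-2-en-1-yl)-4-[(2Z)-3-{[(2-hydroxy-2-methylpropanoyl)oxy]methyl}hepta-2,6-dien-1-yl]-3-methylideneoxolan-2-one | C=C1C(=O)O[C@@H](CC(=C)CO[Si](C)(C)C(C)(C)C)[C@@H]1C/C=C(\COC(=O)C(C)(C)O)CCC=C | intermediate
19 | (4R,5S)-5-[2-(hydroxymethyl)prop-2-en-1-yl]-4-[(2Z)-3-{[(2-hydroxy-2-methylpropanoyl)oxy]methyl}hepta-2,6-dien-1-yl]-3-methylideneoxolan-2-one | C=C1C(=O)O[C@@H](CC(=C)CO)[C@@H]1C/C=C(\COC(=O)C(C)(C)O)CCC=C | intermediate
20 | (1(10)E,4Z,7R,8S)-14-hydroxy-15-[(2-hydroxy-2-methylpropanoyl)oxy]germacra-1(10),4,11(13)-trien-12,8-olide; trans-fused α-methylene-γ-butyrolactone on a cyclodeca-1(10),4-diene | C=C1C(=O)O[C@H]2C/C(CO)=C\CC/C(COC(=O)C(C)(C)O)=C/C[C@H]12 | target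

## Step count and risks

Total steps: 11. Longest linear sequence: 8 (steps 1–6, 10, 11); the aldehyde branch (steps 7–9) is three steps.

**Step 11 (ring-closing metathesis).** Closing a ten-membered ring onto a 1,1-disubstituted olefin to give a trisubstituted alkene may be slow and lose out to oligomerisation. The fallback closes the carbocycle before the lactone, on a conformationally free substrate. It sets out from borate adduct 17: a neutral aqueous work-up (pH 7 buffer) in place of the acid treatment gives the open-chain hydroxy ester F1, and TESCl/imidazole in DMF gives the triethylsilyl ether F2. Ring-closing metathesis of F2 (same ruthenium catalyst, toluene, 0.5 mM, 80 °C), now free of the trans-fused lactone and of the free allylic alcohol, gives the silylated cyclodecadiene ester F3. Treatment with p-TsOH·H2O in MeOH then removes both silyl groups and closes the lactone, coming back to the route at 20.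

**Step 10 (the new method).** The chiral acid may not activate the ester-deactivated boronate enough, or ee/dr may be low. The sense of induction is assigned by analogy with the simple allylboronate series; if it proves opposite, the (S)-acid is used.

**Step 4 (hydroalumination/borylmethylation).** A single olefin geometry must be delivered on a reduction- and base-sensitive skipped enynoate; over-reduction or isomerisation would erode the trans selectivity of step 10. The fallback is a stepwise, known sequence that sets out from 6. Bu3SnH with Pd(PPh3)4 (syn-hydrostannation, tin at the α-carbon) gives the α-stannyl enoate F4. I2 in CH2Cl2 gives the α-iodo enoate F5 with retention. Negishi coupling of F5 with IZnCH2Bpin under Pd(PPh3)4 catalysis installs the borylmethyl group with retention, coming back to the route at 9.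

Further compounds
F1 | step 11 | methyl (3R,4S)-6-{[(tert-butyldimethylsilyl)oxy]methyl}-4-hydroxy-3-[(2Z)-3-{[(2-hydroxy-2-methylpropanoyl)oxy]methyl}hepta-2,6-dien-1-yl]-2-methylidenehept-6-enoate | COC(=O)C(=C)[C@@H](C/C=C(\COC(=O)C(C)(C)O)CCC=C)[C@H](CC(=C)CO[Si](C)(C)C(C)(C)C)O
F2 | step 11 | methyl (3R,4S)-6-{[(tert-butyldimethylsilyl)oxy]methyl}-3-[(2Z)-3-{[(2-hydroxy-2-methylpropanoyl)oxy]methyl}hepta-2,6-dien-1-yl]-2-methylidene-4-[(triethylsilyl)oxy]hept-6-enoate | COC(=O)C(=C)[C@@H](C/C=C(\COC(=O)C(C)(C)O)CCC=C)[C@H](CC(=C)CO[Si](C)(C)C(C)(C)C)O[Si](CC)(CC)CC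
F3 | step 11 | methyl 2-[(1R,2S,4E,8Z)-4-{[(tert-butyldimethylsilyl)oxy]methyl}-8-{[(2-hydroxy-2-methylpropanoyl)oxy]methyl}-2-[(triethylsilyl)oxy]cyclodeca-4,8-dien-1-yl]prop-2-enoate | COC(=O)C(=C)[C@H]1C/C=C(\COC(=O)C(C)(C)O)CC/C=C(CO[Si](C)(C)C(C)(C)C)\C[C@@H]1O[Si](CC)(CC)CC
F4 | step 4 | methyl (2E,5Z)-6-{[(tert-butyldimethylsilyl)oxy]methyl}-2-(tributylstannyl)deca-2,5,9-trienoate | COC(=O)/C([Sn](CCCC)(CCCC)CCCC)=C\C/C=C(\CO[Si](C)(C)C(C)(C)C)CCC=C
F5 | step 4 | methyl (2E,5Z)-6-{[(tert-butyldimethylsilyl)oxy]methyl}-2-iododeca-2,5,9-trienoate | COC(=O)/C(I)=C\C/C=C(\CO[Si](C)(C)C(C)(C)C)CCC=C
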